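**Small charge.** A small charge of free catalyst makes target from starting material and reagent, one of each per target, while the second substrate slowly turns it into spent catalyst.

| flask | starting material | reagent | second substrate | free catalyst | time | remark |
|---|---|---|---|---|---|---|
| dawn | 0.010 M | 5.00 mM | 0.0200 M | 9.9 µM | 6.0 min | everything together at the start |
| spring | 0.010 M (fed, over 80 s) | 5.00 mM | 0.0200 M | 9.9 µM | 6.0 min | all else is in the flask from the start; the feed brings no volume worth counting |
| summer | 0.010 M | 5.00 mM | 0.0200 M (fed, over 80 s) | 9.9 µM | 6.0 min | all else is in the flask from the start; the feed brings no volume worth counting |
| autumn | 0.010 M (in portions, 4, over 80 s) | 5.00 mM | 0.0200 M | 9.9 µM | 6.0 min | first portion at the start, last at 80 s |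

    starting material + reagent + free catalyst → free catalyst + target (k1 = 6.5 × 10⁵ L² mol⁻² s⁻¹)
    second substrate + reagent + free catalyst → free catalyst + second product (k2 = 12000 L² mol⁻² s⁻¹)
    second substrate + free catalyst → spent catalyst (k3 = 1.4 L mol⁻¹ s⁻¹)

- which flask leads in amount of target, in percent of the starting material charged ("all alike" within 1.5 percentage points) (dawn / spring / summer / autumn / all alike)
- how much target is there at the end, in percent of the starting material charged: dawn
- how much target is there at the end, in percent of the starting material charged: spring
- how much target is there at the end, in percent of the starting material charged: summer
- how much target is there at the end, in percent of the starting material charged: autumn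

**Working time.** Against the full second substrate, free catalyst has a lifetime of 35.7 s. I call working time the time in which its summed exposure to second substrate reaches one such lifetime. I leave out the side reaction with reagent, because in dawn, at the charges, it takes reagent at 3.69% of the rate of the main step.

**Dawn's curve.** In dawn, the share of the charge turned to target starts rising at 1.93 min⁻¹. Reagent is the limiting reagent and caps target at 50.0%. The starting slope would reach that cap in 15.5 s, sooner than the working time, so dawn's curve bends early as reagent and free catalyst fall together. For the level, I multiply the excess of starting material over reagent by the first rate constant, the free catalyst charge and the working time, which gives 1.15. The ratio of starting material left to reagent left then grows by the exponential of that number, from 2.00 to 6.31. So I expect dawn to level off at 40.6% of the charge.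

**Slow feeds.** In summer, exposure grows with the square of time and reaches one lifetime at 75.6 s, before the feed ends. That is twice dawn's working time, so the same rule gives 2.43 and a level of 47.7%, just under the cap. In spring, one lifetime passes with 44.6% of the starting material fed. My rule assumes the charge is present, so I give no number and expect less than dawn.

**The result.** The forecast picks summer, with 39.7% for dawn, 25% for spring, 46% for summer and 26% for autumn, saying that slow starting material "wastes the catalyst's early life at low starting material concentration". The flasks give 39.7% for dawn, 24.7% for spring, 46.8% for summer and 26.0% for autumn, so summer leads. Summer's target still reads 46.8% at 60.0 min.

**Heavier feed.** The neighbouring flask is summer with 0.080 M of second substrate. The lifetime of free catalyst against that full charge is 8.93 s, and the same reckoning gives a working time of 37.8 s, half of summer's. The number from the rule becomes 1.22, and the level 41.3%. That flask ends with 39.3% target and 60.7% of the starting material left.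

The numbers of this flask are assumed; the rest is arithmetic.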